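**Retrosynthetic overview**

- The route rests on the tetrahydrofuran (O1, C2–C5): C3 carries CH2OH next to the C3–C4 bond and C4 is bonded to the benzylic (carbonyl) carbon of ring C. This is the imprint of a β-titanoxy radical, born from a terminal epoxide, that has added to an aryl alkyne.
- Late disconnections: phenol benzyl ethers and silyl ethers; the C4 aroyl group from hydroboration–oxidation of a benzylidene alkene followed by base equilibration to the all-trans ring.
- The erythro arylglycerol ether on ring B comes from an auxiliary-controlled syn aldol (C7''–C8'' bond) on the ring B aryloxyacetyl imide, then Mitsunobu inversion at C7''.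
- Key disconnection: the C3–C4 bond and the tetrahydrofuran ring, by Cp2TiCl opening of an epoxy propargyl ether and 5-exo-dig radical closure. The precursor comes from syringaldehyde (vinyl carbinol, kinetic resolution, epoxidation) and an aryl propargyl bromide made by Sonogashira coupling.
- Ring order: rings A, B and C are bought as arenes; the tetrahydrofuran is the only ring constructed (step 9).

Key step: step 9

Remark: ring A is the guaiacyl ring of the glycerol unit, ring B the central syringyl ring, ring C the benzoyl ring; the glycerol carbons are C7'' (benzylic), C8'' (aryloxy) and C9''; the E/Z geometry of the benzylidene intermediates is left open because it is destroyed by the hydroboration.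

**Route**

Step 1
Reactants: 1 4-bromo-2,6-dimethoxyphenol
Product: 2 2-(benzyloxy)-5-bromo-1,3-dimethoxybenzene
Conditions: BnBr, K2CO3, DMF, 60 °C
Reagents that add atoms: benzyl bromide BrCc1ccccc1
Why: Williamson etherification of the phenoxide proceeds despite the two flanking methoxy groups and protects the ring C phenol through all later base, radical and hydride steps.

Step 2
Reactants: 2 2-(benzyloxy)-5-bromo-1,3-dimethoxybenzene; 3 prop-2-yn-1-ol (propargyl alcohol)
Product: 4 3-[4-(benzyloxy)-3,5-dimethoxyphenyl]prop-2-yn-1-ol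
Conditions: PdCl2(PPh3)2 (3 mol %), CuI (5 mol %), Et3N, THF, degassed, 70 °C
Reagents that add atoms: none
Why: Sonogashira coupling (oxidative addition of zerovalent palladium into the aryl bromide, copper acetylide transmetalation, reductive elimination) joins ring C to the three-carbon alkyne and tolerates the free primary alcohol.

Step 3
Reactants: 4 3-[4-(benzyloxy)-3,5-dimethoxyphenyl]prop-2-yn-1-ol
Product: 5 2-(benzyloxy)-5-(3-bromoprop-1-yn-1-yl)-1,3-dimethoxybenzene
Conditions: CBr4, PPh3, CH2Cl2, 0 °C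
Reagents that add atoms: carbon tetrabromide BrC(Br)(Br)Br
Why: Appel bromination displaces the alkoxyphosphonium ion of the primary propargylic alcohol by SN2 under neutral conditions, leaving the benzyl ether and the alkyne untouched.

Step 4
Reactants: 6 syringaldehyde (4-hydroxy-3,5-dimethoxybenzaldehyde)
Product: 7 3,5-dimethoxy-4-(triisopropylsilyloxy)benzaldehyde
Conditions: TIPSCl, imidazole, DMF, rt
Reagents that add atoms: triisopropylsilyl chloride CC(C)[Si](Cl)(C(C)C)C(C)C
Why: Silylation of the acidic phenol; the triisopropylsilyl ether, shielded by two methoxy groups, should resist the alkoxide of step 8 yet leave with fluoride in step 10 without touching benzyl ethers.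

Step 5
Reactants: 7 3,5-dimethoxy-4-(triisopropylsilyloxy)benzaldehyde
Product: 8 rac-1-[3,5-dimethoxy-4-(triisopropylsilyloxy)phenyl]prop-2-en-1-ol
Conditions: CH2=CHMgBr, THF, −78 → 0 °C; sat. NH4Cl
Reagents that add atoms: vinylmagnesium bromide C=C[Mg]Br
Why: Grignard 1,2-addition to the aldehyde gives the racemic allylic alcohol, and the aryl silyl ether is inert at low temperature.

Step 6
Reactants: 8 rac-1-[3,5-dimethoxy-4-(triisopropylsilyloxy)phenyl]prop-2-en-1-ol
Product: 9 (S)-1-[3,5-dimethoxy-4-(triisopropylsilyloxy)phenyl]prop-2-en-1-ol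
Conditions: Ti(OiPr)4 (1.0 equiv), L-(+)-diisopropyl tartrate (1.2 equiv), t-BuOOH (0.65 equiv, decane), 4 Å MS, CH2Cl2, −20 °C, stopped at about 55–60 % conversion
Reagents that add atoms: none
Why: Sharpless kinetic resolution: with the L-(+)-tartrate the (R)-carbinol is epoxidised much faster, so running past half conversion should leave the (S)-alcohol in high enantiomeric purity; its carbinol carbon becomes C2 of the tetrahydrofuran.

Step 7
Reactants: 9 (S)-1-[3,5-dimethoxy-4-(triisopropylsilyloxy)phenyl]prop-2-en-1-ol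
Product: 10 (R)-[3,5-dimethoxy-4-(triisopropylsilyloxy)phenyl](oxiran-2-yl)methanol, mixture of the two oxirane epimers
Conditions: mCPBA, NaHCO3, CH2Cl2, 0 °C → rt
Reagents that add atoms: 3-chloroperbenzoic acid OOC(=O)c1cccc(Cl)c1
Why: Hydroxyl-assisted Prilezhaev epoxidation of the terminal alkene needs no facial selectivity because the oxirane stereocentre is erased in step 9; the carbinol centre is untouched and its descriptor changes from S to R only because the oxiranyl carbon now outranks the aryl group.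

Step 8
Reactants: 10 (R)-[3,5-dimethoxy-4-(triisopropylsilyloxy)phenyl](oxiran-2-yl)methanol; 5 2-(benzyloxy)-5-(3-bromoprop-1-yn-1-yl)-1,3-dimethoxybenzene
Product: 11 2-{(R)-[3-(4-benzyloxy-3,5-dimethoxyphenyl)prop-2-yn-1-yloxy][3,5-dimethoxy-4-(triisopropylsilyloxy)phenyl]methyl}oxirane, both oxirane epimers
Conditions: NaH (1.1 equiv) added to 10 and 5 (1.2 equiv), Bu4NI (cat.), THF, −10 → 0 °C
Reagents that add atoms: none
Why: Williamson ether synthesis in which the sodium alkoxide is trapped by the reactive propargylic bromide, present from the outset, faster than it can migrate the epoxide; no bond to the stereocentre is broken.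

Step 9
Reactants: 11 epoxy propargyl ether (both oxirane epimers)
Product: 13 [(2S,3R)-4-[4-(benzyloxy)-3,5-dimethoxybenzylidene]-2-[3,5-dimethoxy-4-(triisopropylsilyloxy)phenyl]tetrahydrofuran-3-yl]methanol (E/Z mixture; 2,3-trans), via chlorotitanocene alkoxide 12 (not isolated)
Conditions: Cp2TiCl2 (2.5 equiv), Zn dust (excess), THF, rt (green Cp2TiCl solution), added over 1 h to 11 in THF (0.02 M), rt; then 0.5 M HCl, 0 °C
Reagents that add atoms: titanocene dichloride Cp2TiCl2 [Cl-].[Cl-].[Ti+4].c1cc[cH-]c1.c1cc[cH-]c1 (titanium only in 12)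
Why: Cp2TiCl (trivalent titanium) transfers one electron to the oxirane and cleaves its internal C–O bond, so both oxirane epimers give the same secondary β-titanoxy radical at C3; this radical adds 5-exo-dig to the proximal alkyne carbon, forming the C3–C4 bond and closing the O1–C2–C3–C4–C5 ring, and the α-aryl vinyl radical is then reduced by a second Cp2TiCl (or by hydrogen-atom transfer from THF) and protonated on work-up. The closest known reaction type is the titanocene-mediated reductive epoxide opening with radical cyclisation (Nugent–RajanBabu chemistry), which is established for epoxy allyl and propargyl ethers leading to 2-aryl-3-hydroxymethyl tetrahydrofurans. The one new stereocentre, C3, is controlled by the existing C2 centre: in the Beckwith–Houk envelope transition state the ring B aryl group on C2 and the bulky CH2OTiCp2Cl group on C3 lie on opposite faces, which should give the 2,3-trans ring. The step needs regioselective opening to the secondary radical (secured by radical stability at a terminal oxirane), exo over endo closure (the aryl group stabilises the exocyclic vinyl radical and the ether oxygen shortens the tether), and cyclisation faster than capture of the C3 radical by a second titanium centre, which slow addition at high dilution is meant to secure.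

Step 10
Reactants: 13 silyl-protected benzylidene tetrahydrofuran alcohol
Product: 14 4-[(2S,3R)-4-(4-benzyloxy-3,5-dimethoxybenzylidene)-3-(hydroxymethyl)tetrahydrofuran-2-yl]-2,6-dimethoxyphenol
Conditions: Bu4NF (1.1 equiv), THF, 0 °C; sat. NH4Cl
Reagents that add atoms: none
Why: Fluoride-induced Si–O cleavage, driven by the Si–F bond and the good phenoxide leaving group, frees the ring B phenol without affecting benzyl ethers, the alkene or the stereocentres.

Step 11
Reactants: 15 (R)-4-benzyloxazolidin-2-one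
Product: 16 (R)-4-benzyl-3-(bromoacetyl)oxazolidin-2-one
Conditions: n-BuLi, THF, −78 °C; BrCH2COBr, −78 → 0 °C
Reagents that add atoms: bromoacetyl bromide BrCC(Br)=O
Why: N-acylation of the lithiated oxazolidinone occurs at the acid bromide, which is far more electrophilic than the alkyl bromide terminus.

Step 12
Reactants: 14 ring B phenol; 16 (R)-4-benzyl-3-(bromoacetyl)oxazolidin-2-one
Product: 17 (R)-4-benzyl-3-{[4-[(2S,3R)-4-(4-benzyloxy-3,5-dimethoxybenzylidene)-3-(hydroxymethyl)tetrahydrofuran-2-yl]-2,6-dimethoxyphenoxy]acetyl}oxazolidin-2-one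
Conditions: K2CO3, acetone, rt
Reagents that add atoms: none
Why: Williamson O-alkylation: K2CO3 deprotonates only the phenol, and the phenoxide displaces the α-carbonyl bromide by SN2 while the aliphatic hydroxyl stays untouched.

Step 13
Reactants: 17 aryloxyacetyl imide with free CH2OH
Product: 18 tert-butyldimethylsilyl ether of 17 at the C3 CH2OH group
Conditions: TBSCl, imidazole, DMF, 0 °C → rt
Reagents that add atoms: tert-butyldimethylsilyl chloride CC(C)(C)[Si](C)(C)Cl
Why: Silylation of the primary alcohol, so that it neither consumes the boron triflate in step 14 nor is oxidised in step 19.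

Step 14
Reactants: 18 silylated aryloxyacetyl imide; 19 4-(benzyloxy)-3-methoxybenzaldehyde
Product: 21 (R)-4-benzyl-3-[(2R,3S)-2-aryloxy-3-(4-benzyloxy-3-methoxyphenyl)-3-hydroxypropanoyl]oxazolidin-2-one (aryl = ring B unit of 18; syn adduct), via dibutylboron Z-enolate 20 (not isolated)
Conditions: Bu2BOTf (1.2 equiv), iPr2NEt (1.4 equiv), CH2Cl2, −78 → 0 °C; 19, −78 → 0 °C; pH 7 buffer, MeOH, 30 % H2O2, 0 °C
Reagents that add atoms: dibutylboron triflate CCCCB(CCCC)OS(=O)(=O)C(F)(F)F (boron only in 20)
Why: Evans syn aldol: the Z boron enolate reacts through a Zimmerman–Traxler chair on the face opposite the auxiliary benzyl group, which fixes C8'' in the configuration of the target and gives the 2,3-syn (threo) adduct whose carbinol centre C7'' is corrected in step 17.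

Step 15
Reactants: 21 syn aldol adduct
Product: 22 (1S,2S)-1-(4-benzyloxy-3-methoxyphenyl)-2-aryloxypropane-1,3-diol (threo; aryl = ring B unit)
Conditions: LiBH4, MeOH (1 equiv per hydride reagent), THF, 0 °C
Reagents that add atoms: none
Why: Reductive cleavage of the N-acyl oxazolidinone by LiBH4 (hydride attack at the exocyclic imide carbonyl, then reduction of the aldehyde) gives the C9'' primary alcohol and returns the auxiliary, with no epimerisable centre exposed to base.

Step 16
Reactants: 22 threo 1,3-diol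
Product: 23 C9''-O-tert-butyldimethylsilyl ether of 22 (free C7''-OH)
Conditions: TBSCl (1.1 equiv), imidazole, CH2Cl2, 0 °C
Reagents that add atoms: tert-butyldimethylsilyl chloride CC(C)(C)[Si](C)(C)Cl
Why: Silylation selects the primary hydroxyl over the hindered benzylic secondary one.

Step 17
Reactants: 23 threo benzylic alcohol
Product: 24 (1R,2S)-1-(4-benzyloxy-3-methoxyphenyl)-2-aryloxy-3-(tert-butyldimethylsilyloxy)propyl 4-nitrobenzoate (erythro)
Conditions: 4-nitrobenzoic acid, PPh3, DIAD (3 equiv each), toluene, 0 °C → rt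
Reagents that add atoms: 4-nitrobenzoic acid OC(=O)c1ccc(cc1)[N+](=O)[O-]
Why: Mitsunobu reaction: the alkoxyphosphonium ion of the benzylic alcohol is displaced by 4-nitrobenzoate with inversion (SN2), turning threo into erythro (7''R,8''S); the electron-withdrawing β-aryloxy group disfavours ionisation, and the ester then masks O7'' through steps 18 and 19.

Step 18
Reactants: 24 erythro 4-nitrobenzoate with benzylidene alkene
Product: 26 secondary benzylic alcohol: hydration product of the benzylidene alkene of 24 with OH on the carbon bearing ring C and H on C4 (epimer mixture at C4 and at the carbinol carbon), via benzylic alkylborane 25 (not isolated)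
Conditions: BH3·THF (3 equiv), THF, 0 °C → rt; then Me3NO·2H2O (excess), 60 °C
Reagents that add atoms: borane–tetrahydrofuran B.C1CCOC1 (boron only in 25); trimethylamine N-oxide C[N+](C)(C)[O-]
Why: Hydroboration–oxidation: boron adds to the less substituted, benzylic alkene carbon and hydrogen to C4 (syn, anti-Markovnikov addition to a trisubstituted styrene), and the non-basic amine-oxide oxidation of the C–B bond spares the nitrobenzoate; both new centres are removed or equilibrated later.

Step 19
Reactants: 26 secondary benzylic alcohol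
Product: 27 aryl ketone: 4-(4-benzyloxy-3,5-dimethoxybenzoyl)tetrahydrofuran, C4 epimer mixture, other groups as in 24
Conditions: Dess–Martin periodinane, NaHCO3, CH2Cl2, 0 °C → rt
Reagents that add atoms: none
Why: Dess–Martin oxidation converts the only free hydroxyl, the secondary benzylic one, into the aryl ketone under buffered neutral conditions.

Step 20
Reactants: 27 ketone (C4 epimer mixture)
Product: 28 (2S,3R,4S)-ketone with free C7''-OH: all-trans tetrahydrofuran, erythro (7''R,8''S) glycerol unit, two primary silyl ethers and two benzyl ethers retained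
Conditions: K2CO3, MeOH/THF, rt
Reagents that add atoms: none
Why: Methanolysis of the activated 4-nitrobenzoate and, through the ketone enolate, thermodynamic epimerisation of C4 to the all-trans 2,3,4-trisubstituted ring (aroyl trans to the C3 CH2OSi group), which sets C4 as S.

Step 21
Reactants: 28 trans ketone bis-silyl ether
Product: 29 bis-benzyl ether of the target (free C7''-OH, C9''-OH and C3 CH2OH)
Conditions: HF·pyridine, pyridine, THF, 0 °C → rt
Reagents that add atoms: none
Why: Fluoride cleavage of the two primary silyl ethers under buffered, nearly neutral conditions that should not ionise the benzylic C–O bonds or epimerise C4.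

Step 22
Reactants: 29 bis-benzyl ether
Product: 30 CNP0236429.1 (target)
Conditions: H2 (1 atm), Pd/C (10 wt %), EtOAc/MeOH, rt, stopped at full debenzylation
Reagents that add atoms: none
Why: Hydrogenolysis of the two aryl benzyl ethers on palladium is much faster under neutral conditions than cleavage of the benzylic C7''–OH and C2–O1 bonds or reduction of the aryl ketone.

**Compound list**

1 | 4-bromo-2,6-dimethoxyphenol | COc1cc(Br)cc(OC)c1O | starting material
2 | 2-(benzyloxy)-5-bromo-1,3-dimethoxybenzene | COc1cc(Br)cc(OC)c1OCc1ccccc1 | intermediate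
3 | prop-2-yn-1-ol | C#CCO | starting material
4 | 3-[4-(benzyloxy)-3,5-dimethoxyphenyl]prop-2-yn-1-ol | COc1cc(C#CCO)cc(OC)c1OCc1ccccc1 | intermediate
5 | 2-(benzyloxy)-5-(3-bromoprop-1-yn-1-yl)-1,3-dimethoxybenzene | COc1cc(C#CCBr)cc(OC)c1OCc1ccccc1 | intermediate
6 | syringaldehyde | COc1cc(C=O)cc(OC)c1O | starting material
7 | 3,5-dimethoxy-4-(triisopropylsilyloxy)benzaldehyde | COc1cc(C=O)cc(OC)c1O[Si](C(C)C)(C(C)C)C(C)C | intermediate
8 | rac-1-[3,5-dimethoxy-4-(triisopropylsilyloxy)phenyl]prop-2-en-1-ol | C=CC(O)c1cc(OC)c(O[Si](C(C)C)(C(C)C)C(C)C)c(OC)c1 | intermediate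
9 | (S)-1-[3,5-dimethoxy-4-(triisopropylsilyloxy)phenyl]prop-2-en-1-ol | C=C[C@H](O)c1cc(OC)c(O[Si](C(C)C)(C(C)C)C(C)C)c(OC)c1 | intermediate
10 | (R)-[3,5-dimethoxy-4-(triisopropylsilyloxy)phenyl](oxiran-2-yl)methanol, both oxirane epimers | COc1cc([C@H](C2CO2)O)cc(OC)c1O[Si](C(C)C)(C(C)C)C(C)C | intermediate
11 | epoxy propargyl ether (key-step precursor), both oxirane epimers | COc1cc([C@H](C2CO2)OCC#Cc2cc(OC)c(OCc3ccccc3)c(OC)c2)cc(OC)c1O[Si](C(C)C)(C(C)C)C(C)C | intermediate
12 | chlorotitanocene alkoxide of 13 | COc1cc([C@H]2OCC(=Cc3cc(OC)c(OCc4ccccc4)c(OC)c3)[C@@H]2CO[Ti](Cl)(C2C=CC=C2)C2C=CC=C2)cc(OC)c1O[Si](C(C)C)(C(C)C)C(C)C | intermediate (not isolated)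
13 | [(2S,3R)-4-[4-(benzyloxy)-3,5-dimethoxybenzylidene]-2-[3,5-dimethoxy-4-(triisopropylsilyloxy)phenyl]tetrahydrofuran-3-yl]methanol | COc1cc([C@H]2OCC(=Cc3cc(OC)c(OCc4ccccc4)c(OC)c3)[C@@H]2CO)cc(OC)c1O[Si](C(C)C)(C(C)C)C(C)C | intermediate
14 | 4-[(2S,3R)-4-(4-benzyloxy-3,5-dimethoxybenzylidene)-3-(hydroxymethyl)tetrahydrofuran-2-yl]-2,6-dimethoxyphenol | COc1cc([C@H]2OCC(=Cc3cc(OC)c(OCc4ccccc4)c(OC)c3)[C@@H]2CO)cc(OC)c1O | intermediate
15 | (R)-4-benzyloxazolidin-2-one | O=C1N[C@H](Cc2ccccc2)CO1 | starting material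
16 | (R)-4-benzyl-3-(bromoacetyl)oxazolidin-2-one | O=C(CBr)N1[C@H](Cc2ccccc2)COC1=O | intermediate
17 | ring B aryloxyacetyl imide with free CH2OH | COc1cc([C@H]2OCC(=Cc3cc(OC)c(OCc4ccccc4)c(OC)c3)[C@@H]2CO)cc(OC)c1OCC(=O)N1[C@H](Cc2ccccc2)COC1=O | intermediate
18 | silyl ether of 17 | COc1cc([C@H]2OCC(=Cc3cc(OC)c(OCc4ccccc4)c(OC)c3)[C@@H]2CO[Si](C)(C)C(C)(C)C)cc(OC)c1OCC(=O)N1[C@H](Cc2ccccc2)COC1=O | intermediate
19 | 4-(benzyloxy)-3-methoxybenzaldehyde | COc1cc(C=O)ccc1OCc1ccccc1 | starting material
20 | dibutylboron Z-enolate of 18 | COc1cc([C@H]2OCC(=Cc3cc(OC)c(OCc4ccccc4)c(OC)c3)[C@@H]2CO[Si](C)(C)C(C)(C)C)cc(OC)c1O/C=C(\OB(CCCC)CCCC)N1[C@H](Cc2ccccc2)COC1=O | intermediate (not isolated)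
21 | (2R,3S) syn aldol adduct | COc1cc([C@H]2OCC(=Cc3cc(OC)c(OCc4ccccc4)c(OC)c3)[C@@H]2CO[Si](C)(C)C(C)(C)C)cc(OC)c1O[C@H]([C@@H](O)c1ccc(OCc2ccccc2)c(OC)c1)C(=O)N1[C@H](Cc2ccccc2)COC1=O | intermediate
22 | threo (1S,2S) 1,3-diol | COc1cc([C@H]2OCC(=Cc3cc(OC)c(OCc4ccccc4)c(OC)c3)[C@@H]2CO[Si](C)(C)C(C)(C)C)cc(OC)c1O[C@H]([C@@H](O)c1ccc(OCc2ccccc2)c(OC)c1)CO | intermediate
23 | C9''-O-silyl ether of 22 | COc1cc([C@H]2OCC(=Cc3cc(OC)c(OCc4ccccc4)c(OC)c3)[C@@H]2CO[Si](C)(C)C(C)(C)C)cc(OC)c1O[C@H]([C@@H](O)c1ccc(OCc2ccccc2)c(OC)c1)CO[Si](C)(C)C(C)(C)C | intermediate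
24 | erythro (1R,2S) 4-nitrobenzoate | COc1cc([C@H]2OCC(=Cc3cc(OC)c(OCc4ccccc4)c(OC)c3)[C@@H]2CO[Si](C)(C)C(C)(C)C)cc(OC)c1O[C@H]([C@H](OC(=O)c1ccc(cc1)[N+](=O)[O-])c1ccc(OCc2ccccc2)c(OC)c1)CO[Si](C)(C)C(C)(C)C | intermediate
25 | benzylic alkylborane from 24 | COc1cc([C@H]2OCC(C(B)c3cc(OC)c(OCc4ccccc4)c(OC)c3)[C@@H]2CO[Si](C)(C)C(C)(C)C)cc(OC)c1O[C@H]([C@H](OC(=O)c1ccc(cc1)[N+](=O)[O-])c1ccc(OCc2ccccc2)c(OC)c1)CO[Si](C)(C)C(C)(C)C | intermediate (not isolated)
26 | secondary benzylic alcohol (epimers at C4 and carbinol) | COc1cc([C@H]2OCC(C(O)c3cc(OC)c(OCc4ccccc4)c(OC)c3)[C@@H]2CO[Si](C)(C)C(C)(C)C)cc(OC)c1O[C@H]([C@H](OC(=O)c1ccc(cc1)[N+](=O)[O-])c1ccc(OCc2ccccc2)c(OC)c1)CO[Si](C)(C)C(C)(C)C | intermediate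
27 | aryl ketone, C4 epimer mixture | COc1cc([C@H]2OCC(C(=O)c3cc(OC)c(OCc4ccccc4)c(OC)c3)[C@@H]2CO[Si](C)(C)C(C)(C)C)cc(OC)c1O[C@H]([C@H](OC(=O)c1ccc(cc1)[N+](=O)[O-])c1ccc(OCc2ccccc2)c(OC)c1)CO[Si](C)(C)C(C)(C)C | intermediate
28 | (2S,3R,4S) trans ketone, free C7''-OH, bis-silyl ether | COc1cc([C@H]2OC[C@@H](C(=O)c3cc(OC)c(OCc4ccccc4)c(OC)c3)[C@@H]2CO[Si](C)(C)C(C)(C)C)cc(OC)c1O[C@H]([C@H](O)c1ccc(OCc2ccccc2)c(OC)c1)CO[Si](C)(C)C(C)(C)C | intermediate
29 | bis-benzyl ether of the target | COc1cc([C@H]2OC[C@@H](C(=O)c3cc(OC)c(OCc4ccccc4)c(OC)c3)[C@@H]2CO)cc(OC)c1O[C@H]([C@H](O)c1ccc(OCc2ccccc2)c(OC)c1)CO | intermediate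
30 | CNP0236429.1 | COc1cc([C@@H](O)[C@H](CO)Oc2c(OC)cc([C@H]3OC[C@@H](C(=O)c4cc(OC)c(O)c(OC)c4)[C@@H]3CO)cc2OC)ccc1O | target

**Step count and risk**

Total step count: 22. Longest linear sequence: 18 steps (steps 4–10 and 12–22, from syringaldehyde).

Steps most likely to fail:

Step 9. The C3 radical may be captured by a second titanium centre before it cyclises, which leads to deoxygenation of the epoxide, or the closure may show poor 2,3-trans selectivity. The fallback generates the same C3 radical with tin hydride. It sets out from 11: opening of the terminal oxirane with benzoic acid (cat. Bu4NBr, MeCN, 70 °C) should give the hydroxy benzoate F1. Acylation with phenyl chlorothionoformate (pyridine, DMAP) gives the thionocarbonate F2. Barton–McCombie-type radical generation (Bu3SnH, AIBN, toluene, 90 °C, slow addition) with 5-exo-dig closure gives the benzoate F3. Methanolysis (K2CO3, MeOH) returns to the route at 13; any material that also loses the silyl group is 14 and goes on into step 12.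

Step 17. The activated electron-rich benzylic alcohol may ionise partly, so that inversion is not clean, or may eliminate to the enol ether. The fallback replaces substitution by oxidation and chelation-controlled reduction. It sets out from 23: Dess–Martin oxidation gives the α-aryloxy ketone F4. Reduction with Zn(BH4)2 (Et2O, −20 °C), directed by a Cram chelate between the carbonyl and the aryloxy oxygen, should give the erythro alcohol F5. Acylation with 4-nitrobenzoyl chloride (pyridine) returns to the route at 24.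

Step 8. The alkoxide of 10 may migrate the epoxide (Payne rearrangement) before it is alkylated, or the silyl group may transfer from the phenol oxygen to the alkoxide. The fallback reverses the order of ether formation and epoxidation. It sets out from 9: O-alkylation with 5 (NaH, THF, 0 °C), with no epoxide present, gives the allyl propargyl ether F6. Buffered mCPBA epoxidation of the terminal alkene (CH2Cl2, NaHCO3, rt, prolonged) returns to the route at 11.

**Further compounds**

F1 | step 9 | (3R)-3-[3-(4-benzyloxy-3,5-dimethoxyphenyl)prop-2-yn-1-yloxy]-3-[3,5-dimethoxy-4-(triisopropylsilyloxy)phenyl]-2-hydroxypropyl benzoate, both C2 epimers | COc1cc([C@H](C(O)COC(=O)c2ccccc2)OCC#Cc2cc(OC)c(OCc3ccccc3)c(OC)c2)cc(OC)c1O[Si](C(C)C)(C(C)C)C(C)C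
F2 | step 9 | O-phenyl thionocarbonate of F1 | COc1cc([C@H](C(OC(=S)Oc2ccccc2)COC(=O)c2ccccc2)OCC#Cc2cc(OC)c(OCc3ccccc3)c(OC)c2)cc(OC)c1O[Si](C(C)C)(C(C)C)C(C)C
F3 | step 9 | benzoate of 13 | COc1cc([C@H]2OCC(=Cc3cc(OC)c(OCc4ccccc4)c(OC)c3)[C@@H]2COC(=O)c2ccccc2)cc(OC)c1O[Si](C(C)C)(C(C)C)C(C)C
F4 | step 17 | (S)-1-(4-benzyloxy-3-methoxyphenyl)-2-aryloxy-3-(tert-butyldimethylsilyloxy)propan-1-one (aryl = ring B unit of 23) | COc1cc([C@H]2OCC(=Cc3cc(OC)c(OCc4ccccc4)c(OC)c3)[C@@H]2CO[Si](C)(C)C(C)(C)C)cc(OC)c1O[C@H](C(=O)c1ccc(OCc2ccccc2)c(OC)c1)CO[Si](C)(C)C(C)(C)C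
F5 | step 17 | erythro (1R,2S) alcohol, C7'' epimer of 23 | COc1cc([C@H]2OCC(=Cc3cc(OC)c(OCc4ccccc4)c(OC)c3)[C@@H]2CO[Si](C)(C)C(C)(C)C)cc(OC)c1O[C@H]([C@H](O)c1ccc(OCc2ccccc2)c(OC)c1)CO[Si](C)(C)C(C)(C)C
F6 | step 8 | (S)-allyl propargyl ether of 9 with 5 | C=C[C@H](OCC#Cc1cc(OC)c(OCc2ccccc2)c(OC)c1)c1cc(OC)c(O[Si](C(C)C)(C(C)C)C(C)C)c(OC)c1
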